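Read the last column.

| flask | solid electrophile | free base | protonated nucleophile | remark | time |
|---|---|---|---|---|---|
| beta | 0.23 M | 0.34 M | 0.85 M | run made earlier |  |
| eta | 0.17 M | 0.34 M | 0.85 M | run made earlier |  |
| ash | 0.34 M | 0.340 M | 0.850 M |  | 6.0 h |
| oak | 0.34 M | 0.510 M | 0.850 M |  | 6.0 h |
| larch | 0.34 M | 0.770 M | 0.850 M |  | 6.0 h |

- beta (time / min: solid electrophile / %, target / %): 20.0: 95.5, 0.7; 40.0: 92.1, 0; 60.0: 88.6, 0; 80.0: 85.2, 0; 120: 79.8, 0.8
- eta (time / min: solid electrophile / %, target / %): 8.00: 98.0, 0; 25.0: 93.7, 0; 40.0: 89.5, 0; 60.0: 84.7, 0; 90.0: 78.1, 0.3; 120: 72.9, 0.7

(standard deviation of a reading: 0.3 percentage points)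

- part of the solid electrophile that has reacted (what has only dissolved counts as not reacted) at the end, ash
- part of the solid electrophile that has reacted (what has only dissolved counts as not reacted) at the end, oak
- part of the solid electrophile that has reacted (what has only dissolved counts as not reacted) at the end, larch
- what raising the concentration of free base from its lowest to its highest value here does to the part of the solid electrophile that has reacted (what has only dissolved counts as not reacted) (changes below 5 percentage points count as none) (it rises / it falls / no change)

- what was read earlier has a scatter of 0.3 percentage points, one standard deviation
- at the start none of the solid electrophile is in solution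
- what has only dissolved of solid electrophile counts as not reacted
- a reading or a percentage of target counts all its forms, free or not
- no earlier run changes the charge of free base; that part of a forecast is a guess

*What has left the solid by the last reading?* At 120 min, 0.0465 M in the beta run and 0.0461 M in the eta run: the same molar loss from different charges.

*Has that reacted?* What has only dissolved doesn't count, so I read the target. It stands at 0.00184 M in beta and 0.00119 M in eta, hardly any of the loss.

*What do you carry forward?* The loss runs nearly steadily. If what has dissolved turns into target after a mean wait, the lag time, then [target] is the loss times the time, over 2 lag times, and it grows with the square of the time, as in an induction period. Both runs together read as a lag time of 30.5 h, longer than the 6.0 h asked about.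

*Where is that weak?* It rests on readings of 0.8% and 0.7% against a scatter of 0.3 percentage points, and the square is assumed, not read.

*And ash at its end?* The mean steady loss carried on to the end, with that lag time of 30.5 h, gives as a part of the charge 4.01%.

*Oak and larch?* No run changes the free base, so this is a guess. If the rate were proportional to free base, larch would reach 9.08%, which is 5.1 points above ash and barely past the margin of 5 points. I commit to no change.

The forecast says 27%, 38% and 55%, and it rises, holding “so it is going to an intermediate and the loss is what counts”. There we part: it reckons from the loss, I from the target.

    electrophile + nucleophile → acid set free + target (k = 0.576 M⁻¹ h⁻¹)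
    nucleophile + acid set free ⇌ protonated nucleophile, settled at all times (K = 1370 M⁻¹)
    acid set free + free base ⇌ salt of the base (K = 11200 M⁻¹, k = 10.9 M⁻¹ h⁻¹)
    free base + target ⇌ idle adduct, settled at all times (K = 76.9 M⁻¹)
    solid electrophile ⇌ electrophile, rate k5*(cs5 - [electrophile]) while solid is left; crystals form when [electrophile] > cs5 (solubility = 0.110 M, k = 0.268 h⁻¹)
    acid set free + target → side product (k = 0.302 M⁻¹ h⁻¹)

The flask gives 4.77%, 5.84% and 7.11% for ash, oak and larch: no change, with 2.3 points from lowest to highest base, and the lag time's figure for ash was 4.01%. In larch at 1.51 h the electrophile has a half-life of 11 h by its reaction with nucleophile, longer than the 6.0 h of the run, and at the end it is still made 1.43 times as fast as it is used up, each taken net.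

Take a neighbour of larch with 0.14 M of solid electrophile, all else held. The lag time of 30.5 h gives 9.76%, and multiplied by the factor 1.77 between larch and the lag time's figure for that charge, 17.3%. The flask gives 17.3%.

All runs are simulated for substances that don't exist, noise included.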